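What is left of Q in the ochre run shrinks from 33.0% at 1.00 h to 22.5% at 4.00 h, while E beside it goes from 37.6% to 37.8%. Here are the runs and the questions.

in all of them: J 11.4 mM

| flask | D | L | remark | time |
|---|---|---|---|---|
| ochre | 8 mM | 12.6 mM | run made earlier |  |
| violet | 18 mM | 12.6 mM | run made earlier |  |
| grey | 12 mM | 25 mM | run made earlier |  |
| flask | 12 mM | 12.6 mM |  | 3.0 h |

| run | time / h | E / % | Q / % |
|---|---|---|---|
| ochre | 0.250 | 30.7 | 32.7 |
| ochre | 0.500 | 35.8 | 34.8 |
| ochre | 1.00 | 37.6 | 33.0 |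
| ochre | 2.00 | 37.3 | 29.6 |
| ochre | 4.00 | 37.8 | 22.5 |
| violet | 0.250 | 25.4 | 25.8 |
| violet | 0.500 | 27.8 | 28.1 |
| violet | 1.00 | 29.8 | 26.3 |
| violet | 2.00 | 29.8 | 23.3 |
| violet | 4.00 | 29.4 | 18.2 |
| grey | 0.333 | 21.0 | 40.8 |
| grey | 0.833 | 22.3 | 41.0 |
| grey | 1.50 | 22.8 | 37.4 |
| grey | 2.50 | 23.2 | 32.9 |
| grey | 4.00 | 22.3 | 27.9 |

(each reading ± 0.5 percentage points)

* ratio of E to Q at 30 s
* ratio of E to Q at 10 min
* ratio of E to Q at 3.0 h

- the numbers in the tables scatter with a standard deviation of 0.5 percentage points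

I read the fall of Q from the 1.00 h row of ochre and violet and the 1.50 h row of grey to the last row as a first-order loss. That gives 0.128 h⁻¹ in ochre, 0.123 h⁻¹ in violet and 0.117 h⁻¹ in grey, so I take 0.123 h⁻¹.

Now I date Q back to time zero and set E against it. The ratio is 1.01 in ochre and 1.00 in violet, so more D leaves it level. In grey, with 25 mM of L, it is 0.507, about half of ochre.

So I multiply each ratio by cL/cJ. With the charges, the first round gives 1.11, 1.11 and 1.11. But I assume that each Q takes one L and each E one J, so I go round once more with cL and cJ taken halfway through formation. That gives 1.13, 1.14 and 1.13, with mean 1.13. This s is my partition number, the selectivity factor: E formed per Q formed, times cL/cJ at that moment.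

For the flask, s·cJ/cL gives 1.03 at 30 s. With about 4.04 mM of E formed, as the mean of ochre and violet suggests, the halfway ratio is 1.00. Q's loss then lifts this to 1.03 at 10 min and 1.45 at 3.0 h.

The forecast says 0.9 (0.55 to 1.08), 0.95 (0.85 to 1.04) and 1.44 (1.36 to 1.53), on the ground that “E and Q look like a partition from a shared intermediate”. My early values stand higher than its values.

The flask gives 0.994 at 30 s, 0.997 at 10 min and 1.45 at 3.0 h.

    D ⇌ G (K = 0.268, k = 0.00182 s⁻¹)
    L + G → Q (k = 64.3 L mol⁻¹ s⁻¹)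
    J + G → E (k = 70.7 L mol⁻¹ s⁻¹)
    2 D → X (k = 0.0807 L mol⁻¹ s⁻¹)
    Q ⇌ Z (K = 3.40, k = 4.13 × 10⁻⁵ s⁻¹)

At 3.00 h the flask holds 33.6% of E, 23.1% of Q and 11.3% of Z, so E against Q and Z together stands at 0.977. At 30 s in this flask s·cJ/cL gave 1.03 against the 0.994 found. A neighbour flask charged with 5.0 mM of L has s·cJ/cL of 2.58, and it gives 2.50 at 30 s.

The numbers in the tables come from a simulation from invented constants; scatter was added.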